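**Retrosynthetic overview**
1. Target 28 ⇒ spiro enone 23 by C9 enolate hydroxylation, acetylation and silyl-to-isobutyrate exchange at C1; 23 ⇒ spiro enone 21 by MeLi addition and oxidative 1,3-enone transposition.
2. 21 ⇒ bromo ketone 19 by intramolecular enolate alkylation (C5–C4), which closes the five-membered ring and sets the spiro centre.
3. 19 ⇒ enone 6 + aldehyde 16 by an intermolecular lithium aldol addition (C5–C1), which sets the C1 carbinol.
4. 6 ⇒ (R)-pulegone (C10 methyl from the chiral pool); 16 ⇒ Evans alkylation of a 3-methylbut-3-enoyl imide with tert-butyl bromoacetate (sets C3).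
5. Ring order: the six-membered ring is carried in from pulegone; the five-membered ring is built second (aldol, then spiro-alkylation).

Assumption: spiro compounds carry the target's locants (C1–C4 five-membered ring, C5 spiro atom, C6–C10 six-membered ring), so the target is the (1R,3S,5R,9R,10S) isomer; 3-methylbut-3-enoic acid is bought.

**Route**

Step 1
Reactants: 1 (R)-(+)-pulegone
Product: 2 pulegone oxide (both epimers at the epoxide spiro carbon)
Conditions: 30% H2O2, NaOH (cat.), MeOH, 0 °C → rt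
Reagents that add atoms: hydrogen peroxide, OO
Why: Weitz–Scheffer nucleophilic epoxidation of the enone by hydroperoxide leaves the C-methyl stereocentre untouched, and the epimer mixture at the epoxide carbon is irrelevant because that carbon is later stripped to CH.

Step 2
Reactants: 2 pulegone oxide
Product: 4 (5R)-5-methyl-2-(phenylsulfanyl)cyclohexan-1-one (both C2 epimers), via sodium alkoxide adduct 3 (not isolated)
Conditions: PhSNa, THF, reflux; H2O
Reagents that add atoms: sodium thiophenolate, [Na+].[S-]c1ccccc1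
Why: The thiolate opens the epoxide at the carbonyl-activated α-carbon and the tertiary β-alkoxy ketone then undergoes retro-aldol loss of acetone, giving the α-phenylthio ketone with the methyl centre intact.

Step 3
Reactants: 4 (5R)-5-methyl-2-(phenylsulfanyl)cyclohexan-1-one
Product: 6 (R)-5-methylcyclohex-2-en-1-one, via sulfoxide 5 (not isolated)
Conditions: mCPBA (1.0 equiv), CH2Cl2, −78 °C; then CaCO3, toluene, 90 °C
Reagents that add atoms: none
Why: Sulfide oxidation followed by thermal syn-elimination of the α-keto sulfoxide can only run towards C3, so it gives the 2-enone regiospecifically without touching C5.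

Step 4
Reactants: 7 3-methylbut-3-enoic acid; 8 (S)-4-benzyl-1,3-oxazolidin-2-one
Product: 10 (4S)-4-benzyl-3-(3-methylbut-3-enoyl)-1,3-oxazolidin-2-one, via mixed pivalic anhydride 9 (not isolated)
Conditions: PivCl, Et3N, THF, −20 °C; then LiCl, 8, −20 °C → rt
Reagents that add atoms: none
Why: Mixed-anhydride N-acylation of the LiCl-activated oxazolidinone is mild enough to keep the β,γ-double bond out of conjugation.

Step 5
Reactants: 10 (4S)-4-benzyl-3-(3-methylbut-3-enoyl)-1,3-oxazolidin-2-one
Product: 12 tert-butyl (3S)-3-{[(4S)-4-benzyl-2-oxo-1,3-oxazolidin-3-yl]carbonyl}-4-methylpent-4-enoate, via sodium Z-enolate 11 (not isolated)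
Conditions: NaN(SiMe3)2, THF, −78 °C; then BrCH2CO2tBu, −78 → −40 °C; AcOH quench
Reagents that add atoms: tert-butyl bromoacetate, BrCC(=O)OC(C)(C)C
Why: Evans asymmetric alkylation, in which the chelated Z-dienolate is alkylated at its α-carbon on the face opposite the benzyl group, sets the isopropenyl-bearing centre (later C3) as S.

Step 6
Reactants: 12 alkylated imide
Product: 13 tert-butyl (3S)-3-(hydroxymethyl)-4-methylpent-4-enoate
Conditions: LiBH4, H2O (1 equiv), Et2O, 0 °C
Reagents that add atoms: none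
Why: LiBH4 reductively cleaves the activated imide carbonyl in preference to the tert-butyl ester and under non-epimerising conditions, releasing the auxiliary.

Step 7
Reactants: 13 tert-butyl (3S)-3-(hydroxymethyl)-4-methylpent-4-enoate
Product: 14 tert-butyl (3S)-3-(bromomethyl)-4-methylpent-4-enoate
Conditions: CBr4, PPh3, CH2Cl2, 0 °C
Reagents that add atoms: carbon tetrabromide, BrC(Br)(Br)Br
Why: Appel bromination proceeds by SN2 displacement at the primary carbon, so the adjacent stereocentre and the alkene are untouched.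

Step 8
Reactants: 14 tert-butyl (3S)-3-(bromomethyl)-4-methylpent-4-enoate
Product: 16 (3S)-3-(bromomethyl)-4-methylpent-4-enal, via aluminium hemiacetal 15 (not isolated)
Conditions: iBu2AlH (1.1 equiv), CH2Cl2, −78 °C; MeOH, then aq. KNaC4H4O6
Reagents that add atoms: none
Why: Partial ester reduction stops at the aldehyde because the tetrahedral aluminium hemiacetal of the bulky tert-butyl ester is stable at −78 °C and collapses only on work-up, and the primary bromide is inert to the hydride.

Step 9
Reactants: 6 (R)-5-methylcyclohex-2-en-1-one; 16 (3S)-3-(bromomethyl)-4-methylpent-4-enal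
Product: 18 (5R,6R)-6-[(1R,3S)-4-bromo-1-hydroxy-3-(prop-1-en-2-yl)butyl]-5-methylcyclohex-2-en-1-one, via lithium dienolate 17 (not isolated)
Conditions: LiN(iPr)2, THF, −78 °C; then 16, −78 °C, 20 min; AcOH quench at −78 °C
Reagents that add atoms: none
Why: In this directed lithium aldol addition the kinetic α'-enolate is attacked anti to the neighbouring methyl through a chair Zimmerman–Traxler transition state of the ring-locked E(O)-enolate, giving the anti aldol with the carbinol (later C1) R; minor carbinol epimers are removed by chromatography and the ring α-centre is erased later.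

Step 10
Reactants: 18 aldol adduct
Product: 19 (5R,6R)-6-[(1R,3S)-4-bromo-1-{[tert-butyl(dimethyl)silyl]oxy}-3-(prop-1-en-2-yl)butyl]-5-methylcyclohex-2-en-1-one
Conditions: TBSOTf, 2,6-lutidine, CH2Cl2, −78 → 0 °C
Reagents that add atoms: tert-butyldimethylsilyl triflate, CC(C)(C)[Si](C)(C)OS(=O)(=O)C(F)(F)F
Why: Silylation with the triflate and a hindered base protects the hindered β-hydroxy ketone without retro-aldol or dehydration.

Step 11
Reactants: 19 silyl ether bromide
Product: 21 (1R,3S,5S,10R)-1-{[tert-butyl(dimethyl)silyl]oxy}-10-methyl-3-(prop-1-en-2-yl)spiro[4.5]dec-7-en-6-one, via lithium enolate 20 (not isolated)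
Conditions: LiN(iPr)2 (1.1 equiv), THF, −78 °C (ketone added to base); then DMPU, −78 → 0 °C
Reagents that add atoms: none
Why: In this 5-(enolexo)-exo-tet intramolecular enolate alkylation the bromomethyl carbon bonds anti to the C10 methyl, from the side-chain conformer of least A(1,3) strain (carbinol H eclipsing the enolate C–O), which the 1R centre places on that same face, so the spiro centre forms with C4 anti and C1 syn to the methyl.

Step 12
Reactants: 21 spiro enone
Product: 22 (1R,3S,5S,10R)-1-{[tert-butyl(dimethyl)silyl]oxy}-6,10-dimethyl-3-(prop-1-en-2-yl)spiro[4.5]dec-7-en-6-ol (both C6 epimers)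
Conditions: MeLi, Et2O, −78 → 0 °C; H2O
Reagents that add atoms: methyllithium, [Li]C
Why: MeLi adds 1,2 to the enone carbonyl, which has no α-hydrogen on its spiro side, and both carbinol epimers converge in the next step.

Step 13
Reactants: 22 tertiary allylic alcohol
Product: 23 (1R,3S,5R,10R)-1-{[tert-butyl(dimethyl)silyl]oxy}-6,10-dimethyl-3-(prop-1-en-2-yl)spiro[4.5]dec-6-en-8-one
Conditions: pyridinium chlorochromate (C5H5NH)(CrO3Cl), 4 Å MS, CH2Cl2, rt
Reagents that add atoms: pyridinium chlorochromate, [O-][Cr](=O)(=O)Cl.c1cc[nH+]cc1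
Why: Dauben-type oxidative 1,3-transposition, in which the tertiary chromate ester undergoes a [3,3] shift and the secondary allylic chromate is oxidised, delivers the 6-methyl-6-en-8-one without affecting the silyl ether or the isopropenyl group.

Step 14
Reactants: 23 transposed spiro enone
Product: 25 (1R,3S,5R,9R,10S)-1-{[tert-butyl(dimethyl)silyl]oxy}-9-hydroxy-6,10-dimethyl-3-(prop-1-en-2-yl)spiro[4.5]dec-6-en-8-one, via sodium dienolate 24 (not isolated)
Conditions: NaN(SiMe3)2, THF, −78 °C; then 2-(phenylsulfonyl)-3-phenyloxaziridine, −78 °C; AcOH quench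
Reagents that add atoms: 2-(phenylsulfonyl)-3-phenyloxaziridine, O=S(=O)(N1OC1c1ccccc1)c1ccccc1
Why: In this Davis enolate hydroxylation the kinetic α'-enolate (C8–C9) takes oxygen on the face anti to the adjacent C10 methyl, giving the trans 9R alcohol, and the oxaziridine does not epoxidise the isopropenyl group.

Step 15
Reactants: 25 α'-hydroxy enone
Product: 26 (1R,3S,5R,9R,10S)-1-{[tert-butyl(dimethyl)silyl]oxy}-6,10-dimethyl-8-oxo-3-(prop-1-en-2-yl)spiro[4.5]dec-6-en-9-yl acetate
Conditions: Ac2O, pyridine, DMAP (cat.), CH2Cl2, 0 °C → rt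
Reagents that add atoms: acetic anhydride, CC(=O)OC(C)=O
Why: DMAP-catalysed acetylation of the secondary α-ketol is fast under conditions too mild to epimerise C9.

Step 16
Reactants: 26 silyl ether acetate
Product: 27 (1R,3S,5R,9R,10S)-1-hydroxy-6,10-dimethyl-8-oxo-3-(prop-1-en-2-yl)spiro[4.5]dec-6-en-9-yl acetate
Conditions: HF·pyridine, pyridine, THF, 0 °C → rt
Reagents that add atoms: none
Why: Buffered acidic fluoride desilylation frees the C1 alcohol without the basic conditions that could move or cleave the acetate or epimerise C9.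

Step 17
Reactants: 27 C1 alcohol
Product: 28 (1R,3S,5R,9R,10S)-9-acetoxy-6,10-dimethyl-8-oxo-3-(prop-1-en-2-yl)spiro[4.5]dec-6-en-1-yl 2-methylpropanoate (target)
Conditions: iPrCOCl, pyridine, DMAP (cat.), CH2Cl2, 0 °C → rt
Reagents that add atoms: 2-methylpropanoyl chloride, CC(C)C(Cl)=O
Why: DMAP-catalysed acylation of the hindered secondary alcohol with the acid chloride proceeds with retention at C1 and completes the target.

**Compound list**
1 | (R)-(+)-pulegone, (5R)-5-methyl-2-(propan-2-ylidene)cyclohexan-1-one | C[C@@H]1CCC(=C(C)C)C(=O)C1 | starting material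
2 | pulegone oxide, (6R)-2,2,6-trimethyl-1-oxaspiro[2.5]octan-4-one, both epimers at C3 | C[C@@H]1CCC2(OC2(C)C)C(=O)C1 | intermediate
3 | sodium 2-[(4R)-4-methyl-2-oxo-1-(phenylsulfanyl)cyclohexyl]propan-2-olate (not isolated) | [Na+].C[C@@H]1CCC(Sc2ccccc2)(C(C)(C)[O-])C(=O)C1 | intermediate
4 | (5R)-5-methyl-2-(phenylsulfanyl)cyclohexan-1-one, both C2 epimers | C[C@@H]1CCC(Sc2ccccc2)C(=O)C1 | intermediate
5 | (5R)-5-methyl-2-(phenylsulfinyl)cyclohexan-1-one, diastereomer mixture (not isolated) | C[C@@H]1CCC(S(=O)c2ccccc2)C(=O)C1 | intermediate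
6 | (R)-5-methylcyclohex-2-en-1-one | C[C@@H]1CC=CC(=O)C1 | intermediate
7 | 3-methylbut-3-enoic acid | C=C(C)CC(=O)O | starting material
8 | (S)-4-benzyl-1,3-oxazolidin-2-one | O=C1N[C@@H](Cc2ccccc2)CO1 | starting material
9 | 3-methylbut-3-enoic 2,2-dimethylpropanoic anhydride (not isolated) | C=C(C)CC(=O)OC(=O)C(C)(C)C | intermediate
10 | (4S)-4-benzyl-3-(3-methylbut-3-enoyl)-1,3-oxazolidin-2-one | C=C(C)CC(=O)N1[C@@H](Cc2ccccc2)COC1=O | intermediate
11 | sodium (Z)-enolate of 10 (not isolated) | [Na+].C=C(C)/C=C(\[O-])N1[C@@H](Cc2ccccc2)COC1=O | intermediate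
12 | tert-butyl (3S)-3-{[(4S)-4-benzyl-2-oxo-1,3-oxazolidin-3-yl]carbonyl}-4-methylpent-4-enoate | C=C(C)[C@H](CC(=O)OC(C)(C)C)C(=O)N1[C@@H](Cc2ccccc2)COC1=O | intermediate
13 | tert-butyl (3S)-3-(hydroxymethyl)-4-methylpent-4-enoate | C=C(C)[C@@H](CO)CC(=O)OC(C)(C)C | intermediate
14 | tert-butyl (3S)-3-(bromomethyl)-4-methylpent-4-enoate | C=C(C)[C@@H](CBr)CC(=O)OC(C)(C)C | intermediate
15 | diisobutylaluminium hemiacetal of 14 (not isolated) | C=C(C)[C@@H](CBr)CC(OC(C)(C)C)O[Al](CC(C)C)CC(C)C | intermediate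
16 | (3S)-3-(bromomethyl)-4-methylpent-4-enal | C=C(C)[C@@H](CBr)CC=O | intermediate
17 | lithium (3R)-3-methylcyclohexa-1,5-dien-1-olate (not isolated) | [Li+].C[C@@H]1CC=CC([O-])=C1 | intermediate
18 | (5R,6R)-6-[(1R,3S)-4-bromo-1-hydroxy-3-(prop-1-en-2-yl)butyl]-5-methylcyclohex-2-en-1-one | C=C(C)[C@@H](CBr)C[C@@H](O)[C@@H]1C(=O)C=CC[C@H]1C | intermediate
19 | (5R,6R)-6-[(1R,3S)-4-bromo-1-{[tert-butyl(dimethyl)silyl]oxy}-3-(prop-1-en-2-yl)butyl]-5-methylcyclohex-2-en-1-one | C=C(C)[C@@H](CBr)C[C@@H](O[Si](C)(C)C(C)(C)C)[C@@H]1C(=O)C=CC[C@H]1C | intermediate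
20 | lithium C1=C6 enolate of 19 (not isolated) | [Li+].C=C(C)[C@@H](CBr)C[C@@H](O[Si](C)(C)C(C)(C)C)C1=C([O-])C=CC[C@H]1C | intermediate
21 | (1R,3S,5S,10R)-1-{[tert-butyl(dimethyl)silyl]oxy}-10-methyl-3-(prop-1-en-2-yl)spiro[4.5]dec-7-en-6-one | C=C(C)[C@@H]1C[C@@H](O[Si](C)(C)C(C)(C)C)[C@@]2(C1)C(=O)C=CC[C@H]2C | intermediate
22 | (1R,3S,5S,10R)-1-{[tert-butyl(dimethyl)silyl]oxy}-6,10-dimethyl-3-(prop-1-en-2-yl)spiro[4.5]dec-7-en-6-ol, both C6 epimers | C=C(C)[C@@H]1C[C@@H](O[Si](C)(C)C(C)(C)C)[C@@]2(C1)C(C)(O)C=CC[C@H]2C | intermediate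
23 | (1R,3S,5R,10R)-1-{[tert-butyl(dimethyl)silyl]oxy}-6,10-dimethyl-3-(prop-1-en-2-yl)spiro[4.5]dec-6-en-8-one | C=C(C)[C@@H]1C[C@@H](O[Si](C)(C)C(C)(C)C)[C@@]2(C1)C(C)=CC(=O)C[C@H]2C | intermediate
24 | sodium C8=C9 dienolate of 23 (not isolated) | [Na+].C=C(C)[C@@H]1C[C@@H](O[Si](C)(C)C(C)(C)C)[C@@]2(C1)C(C)=CC([O-])=C[C@H]2C | intermediate
25 | (1R,3S,5R,9R,10S)-1-{[tert-butyl(dimethyl)silyl]oxy}-9-hydroxy-6,10-dimethyl-3-(prop-1-en-2-yl)spiro[4.5]dec-6-en-8-one | C=C(C)[C@@H]1C[C@@H](O[Si](C)(C)C(C)(C)C)[C@@]2(C1)C(C)=CC(=O)[C@H](O)[C@H]2C | intermediate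
26 | (1R,3S,5R,9R,10S)-1-{[tert-butyl(dimethyl)silyl]oxy}-6,10-dimethyl-8-oxo-3-(prop-1-en-2-yl)spiro[4.5]dec-6-en-9-yl acetate | C=C(C)[C@@H]1C[C@@H](O[Si](C)(C)C(C)(C)C)[C@@]2(C1)C(C)=CC(=O)[C@H](OC(C)=O)[C@H]2C | intermediate
27 | (1R,3S,5R,9R,10S)-1-hydroxy-6,10-dimethyl-8-oxo-3-(prop-1-en-2-yl)spiro[4.5]dec-6-en-9-yl acetate | C=C(C)[C@@H]1C[C@@H](O)[C@@]2(C1)C(C)=CC(=O)[C@H](OC(C)=O)[C@H]2C | intermediate
28 | (1R,3S,5R,9R,10S)-9-acetoxy-6,10-dimethyl-8-oxo-3-(prop-1-en-2-yl)spiro[4.5]dec-6-en-1-yl 2-methylpropanoate | C=C(C)[C@@H]1C[C@@H](OC(=O)C(C)C)[C@@]2(C1)C(C)=CC(=O)[C@H](OC(C)=O)[C@H]2C | target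

**Step count and risks**
Total steps: 17. Longest linear sequence: 14 steps (steps 4–17, from 3-methylbut-3-enoic acid); the pulegone branch contributes 3 steps before the junction at step 9.

The three steps most likely to fail:

- **Step 9.** The aldol can give too little of the anti carbinol, since lithium enolates of cyclic ketones are only moderately anti-selective. The fallback sets out from 6: soft enolisation with Bu2BOTf and iPr2NEt (CH2Cl2, −78 °C) gives the dibutylboron dienolate F1, whose short B–O bonds tighten the chair transition state. Addition of 16 at −78 °C gives the dibutylboron aldolate F2, and hydrolysis with MeOH and pH 7 buffer comes back to the route at 18 with higher anti selectivity.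

- **Step 11.** The spiro-alkylation can fail if ring closure by the β-branched bromide is slower than loss of silyloxide from the enolate. The fallback sets out from 19: Finkelstein exchange (NaI, acetone, reflux) gives the iodide F3, and its potassium enolate (KN(SiMe3)2, THF, −78 → −40 °C) alkylates at a temperature where β-elimination does not compete. It comes back to the route at 21.

- **Step 14.** The hydroxylation can suffer from enolate addition to the sulfonimine by-product or from imperfect facial selectivity at C9. The fallback sets out from 23: direct α'-acetoxylation with Mn(OAc)3 (benzene, reflux with water removal) installs the acetate in one operation through the manganese enolate. It passes by 25 and comes back to the route at 26; no new compound arises on this way (F0).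

**Further compounds**
F1 | step 9 | dibutyl{[(3R)-3-methylcyclohexa-1,5-dien-1-yl]oxy}borane | C[C@@H]1CC=CC(OB(CCCC)CCCC)=C1
F2 | step 9 | dibutylboron aldolate of 18, (5R,6R)-6-[(1R,3S)-4-bromo-1-(dibutylboranyloxy)-3-(prop-1-en-2-yl)butyl]-5-methylcyclohex-2-en-1-one | C=C(C)[C@@H](CBr)C[C@@H](OB(CCCC)CCCC)[C@@H]1C(=O)C=CC[C@H]1C
F3 | step 11 | (5R,6R)-6-[(1R,3S)-1-{[tert-butyl(dimethyl)silyl]oxy}-4-iodo-3-(prop-1-en-2-yl)butyl]-5-methylcyclohex-2-en-1-one | C=C(C)[C@@H](CI)C[C@@H](O[Si](C)(C)C(C)(C)C)[C@@H]1C(=O)C=CC[C@H]1C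
F0 | step 14 | none | none
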